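## Retrosynthetic overview

1. The target comes from a bis-carbinol tetramethyl ether. Each CH2–CH2 bridge is carried as ArCH(OH)–CH2Ar', and one operation removes both benzylic C–OH groups and all four O-methyl groups.
2. The C–D bridge is cut between two former aldehyde carbons. The ring C aldehyde is the electrophile, and 2,5-dimethoxybenzaldehyde serves as its N-unsubstituted hydrazone, a benzyl-anion equivalent that loses N2.
3. The B–O–C diaryl ether is cut by an Ullmann disconnection into isovanillin and an aryl bromide.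
4. The A–B bridge is cut the same way: 4-bromobenzaldehyde is the electrophile and 3-methoxybenzaldehyde hydrazone is the carbanion equivalent. Each OH is placed next to the ring that carries a para oxygen donor.
5. No ring is formed. Rings A–D are all bought and are joined in the order A–B, then B–O–C, then C–D.

Assumption: the target has no stereocentre, stereogenic axis or C=C bond, so it is achiral and there is no enantiomer to select. The carbinol centres in 4, 6 and 9 are carried as stereoisomer mixtures and are erased in step 4.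

## Route

**Step 1**
Reactants: 1 3-methoxybenzaldehyde; 2 4-bromobenzaldehyde
Product: 4 rac-1-(4-bromophenyl)-2-(3-methoxyphenyl)ethan-1-ol, via hydrazone 3 (not isolated)
Conditions: 1 (1.3 equiv), N2H4·H2O (1.35 equiv), THF, rt, 1 h; then 2 (1.0 equiv), [RuCl2(p-cymene)]2 (1 mol %), Me2PCH2CH2PMe2 (dmpe, 2 mol %), K3PO4 (25 mol %), CsF (1 equiv), THF, 45 °C, 12 h, N2
Reagents that add atoms: none
Why: This is a ruthenium-catalysed carbonyl-umpolung (hydrazone, Wolff–Kishner-type carbanion) addition, in which deprotonated hydrazone 3 and aldehyde 2 bind to divalent ruthenium, C–C bond formation through a six-membered transition state expels N2 so that two aldehyde carbons are joined, the aryl bromide is untouched at 45 °C, and the new carbinol centre is racemic (achiral catalyst) and is deleted in step 4.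

**Step 2**
Reactants: 4 rac-1-(4-bromophenyl)-2-(3-methoxyphenyl)ethan-1-ol; 5 isovanillin (3-hydroxy-4-methoxybenzaldehyde)
Product: 6 rac-3-{4-[1-hydroxy-2-(3-methoxyphenyl)ethyl]phenoxy}-4-methoxybenzaldehyde
Conditions: 5 (1.3 equiv), CuI (10 mol %), N,N-dimethylglycine·HCl (30 mol %), Cs2CO3 (2.5 equiv), 1,4-dioxane, 100 °C, 24 h, Ar
Reagents that add atoms: none
Why: In this ligand-accelerated Ullmann diaryl ether coupling, the monovalent-copper/amino-acid catalyst arylates the caesium phenoxide of 5 much faster than the un-ionised secondary alcohol of 4, the aldehyde is a spectator, and no stereocentre is made or touched.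

**Step 3**
Reactants: 6 rac-3-{4-[1-hydroxy-2-(3-methoxyphenyl)ethyl]phenoxy}-4-methoxybenzaldehyde; 7 2,5-dimethoxybenzaldehyde
Product: 9 2-(2,5-dimethoxyphenyl)-1-(3-{4-[1-hydroxy-2-(3-methoxyphenyl)ethyl]phenoxy}-4-methoxyphenyl)ethan-1-ol (diastereomer mixture), via hydrazone 8 (not isolated)
Conditions: 7 (1.5 equiv), N2H4·H2O (1.55 equiv), THF, rt, 1 h; then 6 (1.0 equiv), [RuCl2(p-cymene)]2 (2.5 mol %), dmpe (5 mol %), K3PO4 (50 mol %), CsF (1 equiv), THF, 45–50 °C, 24 h, N2
Reagents that add atoms: none
Why: This is the same ruthenium-catalysed hydrazone umpolung addition, which runs in protic media so the free carbinol of 6 (the same class of alcohol the reaction itself produces) is tolerated, and the second carbinol centre forms without control, giving about 1:1 diastereomers that converge in step 4.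

**Step 4**
Reactants: 9 bis-carbinol tetramethyl ether
Product: 11 2-(2-{4-hydroxy-3-[4-(2-(3-hydroxyphenyl)ethyl)phenoxy]phenyl}ethyl)benzene-1,4-diol (target), via tetrakis(triethylsilyl) ether 10 (not isolated)
Conditions: B(C6F5)3 (8 mol %), Et3SiH (12 equiv), CH2Cl2, 0 °C to rt, 16 h; then 1 M aq HCl, THF–MeOH, rt, 2 h, Ar
Reagents that add atoms: none
Why: In this B(C6F5)3-catalysed hydrosilane reduction (Gevorgyan–Yamamoto deoxygenation combined with Piers–Rubinsztajn demethylation), silyloxonium ions form at the two benzylic C–O bonds (each para to an oxygen donor) and at the four ArO–CH3 bonds, HB(C6F5)3− then delivers hydride to give CH2 groups and aryl silyl ethers while the diaryl ether and aryl–O bonds cannot ionise, both carbinol stereocentres are erased, and dilute acid frees the four phenols.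

## Compound list

| No. | Name | SMILES | Role |
|---|---|---|---|
| 1 | 3-methoxybenzaldehyde | COc1cccc(C=O)c1 | starting material |
| 2 | 4-bromobenzaldehyde | O=Cc1ccc(Br)cc1 | starting material |
| 3 | (E)-(3-methoxybenzylidene)hydrazine | COc1cccc(/C=N/N)c1 | intermediate |
| 4 | rac-1-(4-bromophenyl)-2-(3-methoxyphenyl)ethan-1-ol | COc1cccc(CC(O)c2ccc(Br)cc2)c1 | intermediate |
| 5 | isovanillin (3-hydroxy-4-methoxybenzaldehyde) | COc1ccc(C=O)cc1O | starting material |
| 6 | rac-3-{4-[1-hydroxy-2-(3-methoxyphenyl)ethyl]phenoxy}-4-methoxybenzaldehyde | COc1cccc(CC(O)c2ccc(Oc3cc(C=O)ccc3OC)cc2)c1 | intermediate |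
| 7 | 2,5-dimethoxybenzaldehyde | COc1ccc(OC)c(C=O)c1 | starting material |
| 8 | (E)-(2,5-dimethoxybenzylidene)hydrazine | COc1ccc(OC)c(/C=N/N)c1 | intermediate |
| 9 | 2-(2,5-dimethoxyphenyl)-1-(3-{4-[1-hydroxy-2-(3-methoxyphenyl)ethyl]phenoxy}-4-methoxyphenyl)ethan-1-ol (mixture of two racemic diastereomers) | COc1cccc(CC(O)c2ccc(Oc3cc(C(O)Cc4cc(OC)ccc4OC)ccc3OC)cc2)c1 | intermediate |
| 10 | tetrakis(triethylsilyl) ether of 11 | CC[Si](CC)(CC)Oc1cccc(CCc2ccc(Oc3cc(CCc4cc(O[Si](CC)(CC)CC)ccc4O[Si](CC)(CC)CC)ccc3O[Si](CC)(CC)CC)cc2)c1 | intermediate |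
| 11 | 2-(2-{4-hydroxy-3-[4-(2-(3-hydroxyphenyl)ethyl)phenoxy]phenyl}ethyl)benzene-1,4-diol (achiral) | Oc1cccc(CCc2ccc(Oc3cc(CCc4cc(O)ccc4O)ccc3O)cc2)c1 | target |

## Step count

- Total steps: 4.
- Longest linear sequence: 4 (1 or 2 → 4 → 6 → 9 → 11).

## Three steps most likely to fail

**Step 3.**
- Risk: aldehyde 6 is an electron-rich anisaldehyde-type electrophile and hydrazone 8 is ortho-substituted. Mixed azine formation and simple Wolff–Kishner reduction of 8 may therefore outrun C–C bond formation.
- Fallback: it sets out from 7 and comes back at 9. Compound 7 is condensed with propane-1,3-dithiol (SCCCS) and BF3·OEt2 in CH2Cl2 to give 2-(2,5-dimethoxyphenyl)-1,3-dithiane F1. F1 is lithiated with n-BuLi in THF at −30 °C, and 2.2 equiv of the anion are added to 6 at −78 °C; the first equivalent takes the OH proton. This gives [2-(2,5-dimethoxyphenyl)-1,3-dithian-2-yl](3-{4-[1-hydroxy-2-(3-methoxyphenyl)ethyl]phenoxy}-4-methoxyphenyl)methanol F2. Raney Ni in EtOH then desulfurises F2 to 9. Any partial loss of benzylic OH at this stage is harmless, because step 4 removes both.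

**Step 2.**
- Risk: the aryl bromide is unactivated, and the phenol is both ortho-substituted and formyl-deactivated. The coupling may be slow, and the aldehyde has to survive 24 h of hot carbonate.
- Fallback: it sets out from 5 and comes back at 9. The order of events is changed so that the ether is made by metal-free SNAr. Hydrazone 8 is added under the step 3 catalyst system to 5, with 1.3 equiv of extra K3PO4 to carry the phenol as its phenoxide, giving 5-[2-(2,5-dimethoxyphenyl)-1-hydroxyethyl]-2-methoxyphenol F3. F3 displaces fluoride from purchased 4-fluorobenzaldehyde F4 (K2CO3, DMF, 110 °C) to give 4-{5-[2-(2,5-dimethoxyphenyl)-1-hydroxyethyl]-2-methoxyphenoxy}benzaldehyde F5. Hydrazone 3 is then added to F5 under the step 1 conditions, which gives 9 directly.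

**Step 4.**
- Risk: eight Si–H events must all finish on one molecule. Traces of water or the many oxygen donors may stall the borane. The ring B carbinol may stop at the silyl ether or eliminate to a stilbene, which is then hydrosilylated.
- Fallback: it sets out from 9 and comes back at 11. Both benzylic C–OH bonds are hydrogenolysed (H2, 4 bar, Pd/C, AcOH, catalytic HClO4, 40 °C) to give 2-{2-[4-methoxy-3-(4-{2-(3-methoxyphenyl)ethyl}phenoxy)phenyl]ethyl}-1,4-dimethoxybenzene F6. F6 is demethylated with BBr3 (8 equiv, CH2Cl2, −78 °C to rt, aqueous work-up under Ar) to give 11.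

## Further compounds

F1 | step 3 | 2-(2,5-dimethoxyphenyl)-1,3-dithiane | COc1ccc(OC)c(C2SCCCS2)c1
F2 | step 3 | [2-(2,5-dimethoxyphenyl)-1,3-dithian-2-yl](3-{4-[1-hydroxy-2-(3-methoxyphenyl)ethyl]phenoxy}-4-methoxyphenyl)methanol | COc1cccc(CC(O)c2ccc(Oc3cc(C(O)C4(SCCCS4)c5cc(OC)ccc5OC)ccc3OC)cc2)c1
F3 | step 2 | 5-[2-(2,5-dimethoxyphenyl)-1-hydroxyethyl]-2-methoxyphenol | COc1ccc(OC)c(CC(O)c2ccc(OC)c(O)c2)c1
F4 | step 2 | 4-fluorobenzaldehyde (purchased) | O=Cc1ccc(F)cc1
F5 | step 2 | 4-{5-[2-(2,5-dimethoxyphenyl)-1-hydroxyethyl]-2-methoxyphenoxy}benzaldehyde | COc1ccc(OC)c(CC(O)c2ccc(OC)c(Oc3ccc(C=O)cc3)c2)c1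
F6 | step 4 | 2-{2-[4-methoxy-3-(4-{2-(3-methoxyphenyl)ethyl}phenoxy)phenyl]ethyl}-1,4-dimethoxybenzene | COc1cccc(CCc2ccc(Oc3cc(CCc4cc(OC)ccc4OC)ccc3OC)cc2)c1
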